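## Retrosynthetic overview

1. Target 18 ⇐ 17 by hydrogenolysis of five benzyl ethers; 17 ⇐ 16 by double catalyst-controlled reduction of the two aryl ketones, which sets both benzylic carbinols.
2. 16 ⇐ 14: the 12-membered diolide is the only ring made and is closed last, by forming the ring A carboxyl–O–CH(CH3) bond through oxidative α-C–H acyloxylation of the ring B ethyl ketone.
3. 14 ⇐ 8 + 12: the first ester C–O bond comes from Mitsunobu alkylation of the ring B carboxylate by the (S)-α-hydroxy ketone of ring A, with inversion.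
4. 8 and 12 ⇐ common keto ester 6 (Davis hydroxylation for ring A; arene C–H hydroxylation, benzylation and ester cleavage for ring B).
5. 6 ⇐ methyl 4-O-methylgallate 1 by benzylation, ortho-magnesiation/Boc2O and Weinreb ketone synthesis.

Assumption: the four stereocentres are read from the SMILES as all (R), each ArCH(OH)–CH(CH3)O unit being the syn (threo) diol; 1 is taken as a catalogue compound (it is also one step from methyl gallate).

## Route

Step 1
Reactants: 1 methyl 3,5-dihydroxy-4-methoxybenzoate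
Product: 2 methyl 3,5-bis(benzyloxy)-4-methoxybenzoate
Conditions: BnBr (2.3 equiv), K2CO3, DMF, 60 °C
Reagents that add atoms: benzyl bromide, BrCc1ccccc1
Why: Williamson ether synthesis on the two equivalent phenols gives benzyl ethers that are removed only in the last step under neutral conditions; no stereocentre is formed.

Step 2
Reactants: 2 methyl 3,5-bis(benzyloxy)-4-methoxybenzoate
Product: 4 2-tert-butyl 1-methyl 3,5-bis(benzyloxy)-4-methoxybenzene-1,2-dicarboxylate, via arylmagnesium amide 3 (not isolated)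
Conditions: Mg(TMP)2·2LiCl (1.2 equiv; TMP = 2,2,6,6-tetramethylpiperidide), THF, −20 → 0 °C; then Boc2O, 0 °C → rt; aq. NH4Cl
Reagents that add atoms: di-tert-butyl dicarbonate, CC(C)(C)OC(=O)OC(=O)OC(C)(C)C
Why: Directed ortho-magnesiation with a Knochel–Hauser-type amide base occurs at the C–H flanked by the ester and a benzyloxy group (the two such positions are equivalent), and acylation of the aryl–Mg bond by Boc2O installs the future lactone carboxyl as a tert-butyl ester orthogonal to the methyl ester.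

Step 3
Reactants: 4 2-tert-butyl 1-methyl 3,5-bis(benzyloxy)-4-methoxybenzene-1,2-dicarboxylate
Product: 6 tert-butyl 2,4-bis(benzyloxy)-3-methoxy-6-propanoylbenzoate, via Weinreb amide 5 (not isolated)
Conditions: MeNHOMe·HCl, i-PrMgCl, THF, −20 → 0 °C; then EtMgBr, 0 °C → rt; aq. NH4Cl
Reagents that add atoms: ethylmagnesium bromide, CC[Mg]Br
Why: One-pot Weinreb ketone synthesis, in which the chloromagnesium amide attacks only the methyl ester (the tert-butyl ester is flanked on both sides and inert) and the chelated tetrahedral adduct stops EtMgBr at the ketone stage.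

Step 4
Reactants: 6 tert-butyl 2,4-bis(benzyloxy)-3-methoxy-6-propanoylbenzoate
Product: 8 tert-butyl 2,4-bis(benzyloxy)-6-[(2S)-2-hydroxypropanoyl]-3-methoxybenzoate, via sodium enolate 7 (not isolated)
Conditions: NaN(SiMe3)2, THF, −78 °C; (camphorsulfonyl)oxaziridine of the handedness that delivers the (S)-alcohol, −78 °C; NH4Cl quench at −78 °C
Reagents that add atoms: (camphorsulfonyl)oxaziridine (enantiopure, but written without stereodescriptors), CC1(C)C2CCC13CS(=O)(=O)N4OC34C2
Why: Davis asymmetric enolate hydroxylation, in which the (Z)-sodium enolate is oxygenated on one face by the chiral N-sulfonyloxaziridine (sense checked by Mosher ester, both antipodes being equally available), setting C-2 as (S) for inversion in step 8, while −78 °C and a cold quench suppress Claisen-type attack on the hindered tert-butyl ester.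

Step 5
Reactants: 6 tert-butyl 2,4-bis(benzyloxy)-3-methoxy-6-propanoylbenzoate
Product: 10 tert-butyl 2,4-bis(benzyloxy)-5-hydroxy-3-methoxy-6-propanoylbenzoate, via aryl hydrogen 4,5-dichlorophthalate 9 (not isolated)
Conditions: 4,5-dichlorophthaloyl peroxide (1.3 equiv), (CF3)2CHOH, 23 °C; then MeOH, Et3N, 40 °C
Reagents that add atoms: 4,5-dichlorophthaloyl peroxide, O=C1OOC(=O)c2cc(Cl)c(Cl)cc12
Why: Metal-free electrophilic arene C–H hydroxylation with a cyclic diacyl peroxide attacks C-5, the only C–H on the electron-rich ring and ortho/para to the two benzyloxy groups, and the first-formed aryl ester shields the phenol from over-oxidation until mild methanolysis.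

Step 6
Reactants: 10 tert-butyl 2,4-bis(benzyloxy)-5-hydroxy-3-methoxy-6-propanoylbenzoate
Product: 11 tert-butyl 2,4,5-tris(benzyloxy)-3-methoxy-6-propanoylbenzoate
Conditions: BnBr, K2CO3, DMF, 60 °C
Reagents that add atoms: benzyl bromide, BrCc1ccccc1
Why: Williamson etherification of the hydrogen-bonded ortho-acyl phenol, with a base too weak to enolise the ketone.

Step 7
Reactants: 11 tert-butyl 2,4,5-tris(benzyloxy)-3-methoxy-6-propanoylbenzoate
Product: 12 2,4,5-tris(benzyloxy)-3-methoxy-6-propanoylbenzoic acid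
Conditions: CF3CO2H/CH2Cl2 (1:4), 0 °C → rt
Reagents that add atoms: none
Why: Acidolysis of the tert-butyl ester (loss of isobutene) leaves benzyl ethers and ketone untouched and gives the keto acid, which equilibrates with its hydroxyphthalide tautomer.

Step 8
Reactants: 8 tert-butyl 2,4-bis(benzyloxy)-6-[(2S)-2-hydroxypropanoyl]-3-methoxybenzoate; 12 2,4,5-tris(benzyloxy)-3-methoxy-6-propanoylbenzoic acid
Product: 13 tert-butyl 2,4-bis(benzyloxy)-3-methoxy-6-[(2R)-2-{[2,4,5-tris(benzyloxy)-3-methoxy-6-propanoylbenzoyl]oxy}propanoyl]benzoate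
Conditions: PPh3, DIAD, toluene, 0 °C → rt
Reagents that add atoms: none
Why: Mitsunobu esterification, in which the carboxylate displaces the activated α-keto carbinol oxygen by SN2 and so forms the first ester C–O bond with inversion, (S) → (R); carboxylate alkylation is used because acyl activation of a 2,6-disubstituted 2-acylbenzoic acid gives pseudo-esters.

Step 9
Reactants: 13 tert-butyl 2,4-bis(benzyloxy)-3-methoxy-6-[(2R)-2-{[2,4,5-tris(benzyloxy)-3-methoxy-6-propanoylbenzoyl]oxy}propanoyl]benzoate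
Product: 14 2,4-bis(benzyloxy)-3-methoxy-6-[(2R)-2-{[2,4,5-tris(benzyloxy)-3-methoxy-6-propanoylbenzoyl]oxy}propanoyl]benzoic acid
Conditions: CF3CO2H/CH2Cl2 (1:4), 0 °C → rt
Reagents that add atoms: none
Why: Acidolysis of the tert-butyl ester frees the ring A carboxyl without touching the hindered aryl ester, the benzyl ethers or the α-acyloxy ketone stereocentre.

Step 10
Reactants: 14 2,4-bis(benzyloxy)-3-methoxy-6-[(2R)-2-{[2,4,5-tris(benzyloxy)-3-methoxy-6-propanoylbenzoyl]oxy}propanoyl]benzoic acid
Product: 16 penta-O-benzyl diketo diolide (12-membered ring; both CH(CH3)–O centres R), via alpha-iodo ketone 15 (not isolated)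
Conditions: chiral N-spiro bis(binaphthyl)azepinium iodide with 3,5-bis(trifluoromethyl)phenyl groups at the 3,3′-positions (10 mol%; both antipodes screened, Bu4NI as achiral control), t-BuOOH (2 equiv), EtOAc, 30 °C, 14 added by syringe pump over 12 h to 1 mM
Reagents that add atoms: none
Why: Proposed new method: catalytic oxidative macro-oxylactonisation, in which iodide is oxidised by t-BuOOH to ammonium hypoiodite, this α-iodinates the enol of the ring B ethyl ketone to alpha-iodo ketone 15 (two epimers that interconvert fast by iodide exchange and enolisation), and the ring A carboxylate, ion-paired with the chiral ammonium cation, displaces iodide by SN2 at the activated α-keto carbon, so that the 12-membered ring, the second ester C–O bond and the (R) centre form in one dynamic kinetic step with return of iodide; the closest known reaction type is the ammonium (hypo)iodite-catalysed oxidative α-acyloxylation of ketones with carboxylic acids (intermolecular and to five- and six-membered lactones) together with the enantioselective hypoiodite cycloetherification of keto phenols, and new here are the macrocyclic ring size, stereocontrol at a plain aryl ethyl ketone and use on a 2-acylbenzoic acid.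

Step 11
Reactants: 16 penta-O-benzyl diketo diolide
Product: 17 penta-O-benzyl target (both ketones reduced to (R)-carbinols)
Conditions: (R)-2-methyl-CBS-oxazaborolidine (40 mol%), BH3·SMe2 (2.5 equiv), THF, −20 °C; MeOH quench, pH 7 buffer
Reagents that add atoms: none
Why: Corey–Bakshi–Shibata reduction, in which catalyst control (the (R)-catalyst gives the (S)-1-arylethanol-type arrangement, named (R) here because the oxygenated chain outranks the aryl group) is matched with the polar Felkin–Anh preference of both α-acyloxy ketones for the syn (1R,2R) carbinol, and the non-nucleophilic boron alkoxides do not attack the ortho lactone carbonyls.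

Step 12
Reactants: 17 penta-O-benzyl target
Product: 18 CNP0086623.2
Conditions: H2 (1 atm), Pd on carbon (10 wt%), EtOAc/MeOH, 23 °C, degassed work-up
Reagents that add atoms: none
Why: Hydrogenolysis of the five aryl benzyl ethers under neutral conditions keeps the secondary benzylic alcohols and both lactones, with no base present to trigger translactonisation to phthalides or isochromanones.

## Compound list

1 | methyl 3,5-dihydroxy-4-methoxybenzoate | COC(=O)c1cc(O)c(OC)c(O)c1 | starting material
2 | methyl 3,5-bis(benzyloxy)-4-methoxybenzoate | COC(=O)c1cc(OCc2ccccc2)c(OC)c(OCc2ccccc2)c1 | intermediate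
3 | [2,4-bis(benzyloxy)-3-methoxy-6-(methoxycarbonyl)phenyl](2,2,6,6-tetramethylpiperidin-1-yl)magnesium, LiCl complex | COC(=O)c1cc(OCc2ccccc2)c(OC)c(OCc2ccccc2)c1[Mg]N1C(C)(C)CCCC1(C)C | intermediate
4 | 2-tert-butyl 1-methyl 3,5-bis(benzyloxy)-4-methoxybenzene-1,2-dicarboxylate | COC(=O)c1cc(OCc2ccccc2)c(OC)c(OCc2ccccc2)c1C(=O)OC(C)(C)C | intermediate
5 | tert-butyl 2,4-bis(benzyloxy)-3-methoxy-6-[methoxy(methyl)carbamoyl]benzoate | CON(C)C(=O)c1cc(OCc2ccccc2)c(OC)c(OCc2ccccc2)c1C(=O)OC(C)(C)C | intermediate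
6 | tert-butyl 2,4-bis(benzyloxy)-3-methoxy-6-propanoylbenzoate | CCC(=O)c1cc(OCc2ccccc2)c(OC)c(OCc2ccccc2)c1C(=O)OC(C)(C)C | intermediate
7 | sodium (1Z)-1-[3,5-bis(benzyloxy)-2-(tert-butoxycarbonyl)-4-methoxyphenyl]prop-1-en-1-olate | C/C=C(\[O-])c1cc(OCc2ccccc2)c(OC)c(OCc2ccccc2)c1C(=O)OC(C)(C)C.[Na+] | intermediate
8 | tert-butyl 2,4-bis(benzyloxy)-6-[(2S)-2-hydroxypropanoyl]-3-methoxybenzoate | C[C@H](O)C(=O)c1cc(OCc2ccccc2)c(OC)c(OCc2ccccc2)c1C(=O)OC(C)(C)C | intermediate
9 | 2-{[4,6-bis(benzyloxy)-3-(tert-butoxycarbonyl)-5-methoxy-2-propanoylphenoxy]carbonyl}-4,5-dichlorobenzoic acid | CCC(=O)c1c(OC(=O)c2cc(Cl)c(Cl)cc2C(=O)O)c(OCc2ccccc2)c(OC)c(OCc2ccccc2)c1C(=O)OC(C)(C)C | intermediate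
10 | tert-butyl 2,4-bis(benzyloxy)-5-hydroxy-3-methoxy-6-propanoylbenzoate | CCC(=O)c1c(O)c(OCc2ccccc2)c(OC)c(OCc2ccccc2)c1C(=O)OC(C)(C)C | intermediate
11 | tert-butyl 2,4,5-tris(benzyloxy)-3-methoxy-6-propanoylbenzoate | CCC(=O)c1c(OCc2ccccc2)c(OCc2ccccc2)c(OC)c(OCc2ccccc2)c1C(=O)OC(C)(C)C | intermediate
12 | 2,4,5-tris(benzyloxy)-3-methoxy-6-propanoylbenzoic acid (in equilibrium with its 3-ethyl-3-hydroxyphthalide tautomer) | CCC(=O)c1c(OCc2ccccc2)c(OCc2ccccc2)c(OC)c(OCc2ccccc2)c1C(=O)O | intermediate
13 | tert-butyl 2,4-bis(benzyloxy)-3-methoxy-6-[(2R)-2-{[2,4,5-tris(benzyloxy)-3-methoxy-6-propanoylbenzoyl]oxy}propanoyl]benzoate | C[C@@H](OC(=O)c1c(OCc2ccccc2)c(OC)c(OCc2ccccc2)c(OCc2ccccc2)c1C(=O)CC)C(=O)c1cc(OCc2ccccc2)c(OC)c(OCc2ccccc2)c1C(=O)OC(C)(C)C | intermediate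
14 | 2,4-bis(benzyloxy)-3-methoxy-6-[(2R)-2-{[2,4,5-tris(benzyloxy)-3-methoxy-6-propanoylbenzoyl]oxy}propanoyl]benzoic acid | C[C@@H](OC(=O)c1c(OCc2ccccc2)c(OC)c(OCc2ccccc2)c(OCc2ccccc2)c1C(=O)CC)C(=O)c1cc(OCc2ccccc2)c(OC)c(OCc2ccccc2)c1C(=O)O | intermediate
15 | 2,4-bis(benzyloxy)-6-[(2R)-2-{[2,4,5-tris(benzyloxy)-6-(2-iodopropanoyl)-3-methoxybenzoyl]oxy}propanoyl]-3-methoxybenzoic acid (both epimers at the iodine-bearing carbon, interconverting) | C[C@@H](OC(=O)c1c(OCc2ccccc2)c(OC)c(OCc2ccccc2)c(OCc2ccccc2)c1C(=O)C(C)I)C(=O)c1cc(OCc2ccccc2)c(OC)c(OCc2ccccc2)c1C(=O)O | intermediate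
16 | penta-O-benzyl diketo diolide: 12-membered dilactone in which the carboxyl of ring A (2,4-bis(benzyloxy)-3-methoxybenzoate) is esterified by the (R)-CH(CH3)–O of the 2-oxypropanoyl chain at C-6 of ring B (2,4,5-tris(benzyloxy)-3-methoxybenzoate), and the carboxyl of ring B by the (R)-CH(CH3)–O of the 2-oxypropanoyl chain at C-6 of ring A | COc1c(OCc3ccccc3)cc2c(c1OCc3ccccc3)C(=O)O[C@H](C)C(=O)c1c(OCc3ccccc3)c(OCc3ccccc3)c(OC)c(OCc3ccccc3)c1C(=O)O[C@H](C)C2=O | intermediate
17 | penta-O-benzyl target: as 16 with both ketones reduced to (R)-configured benzylic carbinols | COc1c(OCc3ccccc3)cc2c(c1OCc3ccccc3)C(=O)O[C@H](C)[C@H](O)c1c(OCc3ccccc3)c(OCc3ccccc3)c(OC)c(OCc3ccccc3)c1C(=O)O[C@H](C)[C@@H]2O | intermediate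
18 | CNP0086623.2, the all-(R) 12-membered diolide with free phenols | COc1c(O)cc2c(c1O)C(=O)O[C@H](C)[C@H](O)c1c(O)c(O)c(OC)c(O)c1C(=O)O[C@H](C)[C@@H]2O | target

## Step count and risks

Total: 12 steps. Longest linear sequence: 11 steps (1 → 2 → 4 → 6 → 10 → 11 → 12 → 13 → 14 → 16 → 17 → 18, i.e. steps 1, 2, 3, 5, 6, 7, 8, 9, 10, 11, 12).

**Step 10 (the proposed new macro-oxylactonisation).** It may fail through poor diastereocontrol, oligomerisation at the turnover-limited dilution, or oxidation of benzyl ethers.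

The fallback uses only known chemistry, sets out from 11 (and uses 8) and returns at 16. Compound 11 is deprotonated with NaN(SiMe3)2 at −78 °C to the sodium enolate F1, which the oxaziridine of step 4, taken as the enantiomer required here, converts into the (S)-hydroxy ketone F2. Et3SiOTf/2,6-lutidine in CH2Cl2 silylates the alcohol and turns the tert-butyl ester into a silyl ester, giving the bis(triethylsilyl) compound F3, whose silyl ester is hydrolysed on aqueous work-up to the silyl-protected acid F4. Mitsunobu esterification of F4 with 8 (PPh3, DIAD, toluene) gives the diester F5 with inversion. CF3CO2H/CH2Cl2/H2O removes the tert-butyl ester and the silyl ether to give the hydroxy acid F6. Mitsunobu macrolactonisation of F6 at 2 mM (PPh3, DIAD, toluene, slow addition) closes the ring with inversion to 16, so both stereocentres come from the Davis/Mitsunobu pair and no catalyst control is needed.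

**Step 5 (arene C–H hydroxylation at a hindered, acyl-deactivated position).** The fallback sets out from 6 and returns at 10. Iodination with N-iodosuccinimide and CF3CO2H (10 mol%) in MeCN gives the aryl iodide F7. Palladium-catalysed coupling with (E)-benzaldoxime as hydroxide surrogate (Pd2(dba)3, tBuBrettPhos, Cs2CO3, DMF, 80 °C) gives the O-aryl oxime F8, which fragments in the flask to phenol 10 and benzonitrile.

**Step 11 (double ketone reduction).** The ring B ketone is di-ortho-substituted and may react slowly or with low selectivity. The fallback sets out from 16 and returns at 17. It replaces the catalytic borane reduction by the stoichiometric chiral reagent (−)-B-chlorodiisopinocampheylborane, (−)-Ipc2BCl, in THF at −25 °C with acetaldehyde work-up. This reagent transfers hydride through a cyclic Meerwein–Ponndorf-type transition state, is the known choice for hindered aryl ketones, and has the sense that gives the same carbinol configuration. This fallback makes no new compound (entry F0).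

## Further compounds

F1 | step 10 | sodium (1Z)-1-[2,3,5-tris(benzyloxy)-6-(tert-butoxycarbonyl)-4-methoxyphenyl]prop-1-en-1-olate | C/C=C(\[O-])c1c(OCc2ccccc2)c(OCc2ccccc2)c(OC)c(OCc2ccccc2)c1C(=O)OC(C)(C)C.[Na+]
F2 | step 10 | tert-butyl 2,4,5-tris(benzyloxy)-6-[(2S)-2-hydroxypropanoyl]-3-methoxybenzoate | C[C@H](O)C(=O)c1c(OCc2ccccc2)c(OCc2ccccc2)c(OC)c(OCc2ccccc2)c1C(=O)OC(C)(C)C
F3 | step 10 | triethylsilyl 2,4,5-tris(benzyloxy)-3-methoxy-6-[(2S)-2-(triethylsilyloxy)propanoyl]benzoate | C[C@H](O[Si](CC)(CC)CC)C(=O)c1c(OCc2ccccc2)c(OCc2ccccc2)c(OC)c(OCc2ccccc2)c1C(=O)O[Si](CC)(CC)CC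
F4 | step 10 | 2,4,5-tris(benzyloxy)-3-methoxy-6-[(2S)-2-(triethylsilyloxy)propanoyl]benzoic acid | C[C@H](O[Si](CC)(CC)CC)C(=O)c1c(OCc2ccccc2)c(OCc2ccccc2)c(OC)c(OCc2ccccc2)c1C(=O)O
F5 | step 10 | tert-butyl 2,4-bis(benzyloxy)-3-methoxy-6-[(2R)-2-({2,4,5-tris(benzyloxy)-3-methoxy-6-[(2S)-2-(triethylsilyloxy)propanoyl]benzoyl}oxy)propanoyl]benzoate | C[C@@H](OC(=O)c1c(OCc2ccccc2)c(OC)c(OCc2ccccc2)c(OCc2ccccc2)c1C(=O)[C@H](C)O[Si](CC)(CC)CC)C(=O)c1cc(OCc2ccccc2)c(OC)c(OCc2ccccc2)c1C(=O)OC(C)(C)C
F6 | step 10 | 2,4-bis(benzyloxy)-3-methoxy-6-[(2R)-2-({2,4,5-tris(benzyloxy)-6-[(2S)-2-hydroxypropanoyl]-3-methoxybenzoyl}oxy)propanoyl]benzoic acid | C[C@@H](OC(=O)c1c(OCc2ccccc2)c(OC)c(OCc2ccccc2)c(OCc2ccccc2)c1C(=O)[C@H](C)O)C(=O)c1cc(OCc2ccccc2)c(OC)c(OCc2ccccc2)c1C(=O)O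
F7 | step 5 | tert-butyl 2,4-bis(benzyloxy)-5-iodo-3-methoxy-6-propanoylbenzoate | CCC(=O)c1c(I)c(OCc2ccccc2)c(OC)c(OCc2ccccc2)c1C(=O)OC(C)(C)C
F8 | step 5 | tert-butyl 2,4-bis(benzyloxy)-5-{[(E)-benzylideneamino]oxy}-3-methoxy-6-propanoylbenzoate | CCC(=O)c1c(O/N=C/c2ccccc2)c(OCc2ccccc2)c(OC)c(OCc2ccccc2)c1C(=O)OC(C)(C)C
F0 | step 11 | none | none
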